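**Plan**

- Cuts: the C2 acetate; C8–C17 and C9–C11 on ring B (both through enol triflates, the C11–C16 chain coming from (R)-methyl hydrogen 3-methylglutarate); C2–C3 of ring A; C10–C1 and C5–C4 on a carvone-derived ring B.
- Feature used: ring A (C1–C5, C10) carries a cis-2α,3α-diol, C2–O equatorial and C3–O axial beside the C4 gem-dimethyl group. C2 and C3 are both carbinol carbons, so their bond can come from reductive coupling of two aldehyde arms that sit trans on C10 and C5 of ring B.
- Forward: ring B is (R)-carvone; Mukaiyama–Michael addition makes C4–C5, enolate alkylation makes C10–C1, and the isopropenyl group is then excised. Ring A closes by SmI2 pinacol coupling. The chain (C9–C11) and the C8 methyl are then joined to ring B by two Negishi couplings.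
- Stereochemistry: C5 from the carvone stereocentre (anti addition), C10 by alkylation anti to the C5 arm, C2/C3 from the samarium chelate and the axial methyl groups, C9 from α-face hydroboration, C13 from the chiral-pool hemiester.

Key step: step 7

Remark: labdane numbering is used for all intermediates (ring A C1–C5/C10, ring B C5–C10, chain C11–C16, C17 on C8), and α is the face opposite the C10 methyl group. (R)-Carvone and (R)-methyl hydrogen 3-methylglutarate are assumed to be commercial materials of high enantiomeric purity.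

**Route**

Step 1
Reactants: 1 (R)-(−)-carvone; 2 1-methoxy-2-methyl-1-(trimethylsilyloxy)prop-1-ene
Product: 3 methyl 2-methyl-2-[(1R,5R)-2-methyl-5-(prop-1-en-2-yl)-3-(trimethylsilyloxy)cyclohex-2-en-1-yl]propanoate
Conditions: HN(SO2CF3)2 (2 mol%), CH2Cl2, −78 °C; Et3N quench; used without chromatography
Reagents that add atoms: none
Why: Lewis-acid-catalysed Mukaiyama–Michael addition in which Me3SiN(SO2CF3)2 formed in situ activates the enone and the ketene acetal attacks the β-carbon (C5) by axial approach anti to the pseudo-equatorial isopropenyl group, which sets C5 with its arm trans to isopropenyl, while silyl transfer leaves the C9–C10 enol ether regiodefined.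

Step 2
Reactants: 3 methyl 2-methyl-2-[(1R,5R)-2-methyl-5-(prop-1-en-2-yl)-3-(trimethylsilyloxy)cyclohex-2-en-1-yl]propanoate; 4 methyl bromoacetate
Product: 6 methyl 2-[(1R,2S,5R)-2-(2-methoxy-2-oxoethyl)-2-methyl-3-oxo-5-(prop-1-en-2-yl)cyclohexyl]-2-methylpropanoate, via ammonium enolate 5 (not isolated)
Conditions: [PhCH2NMe3]F (dried), 4 Å MS, THF, 0 °C; then 4, 0 °C → rt
Reagents that add atoms: none
Why: Fluoride-promoted regiospecific alkylation of a silyl enol ether, in which the ammonium enolate is C-alkylated by the reactive α-bromo ester on the face of C10 anti to the bulky pseudo-axial C5 substituent, which sets the C10 quaternary centre with the acetate arm trans to the C5 arm.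

Step 3
Reactants: 6 methyl 2-[(1R,2S,5R)-2-(2-methoxy-2-oxoethyl)-2-methyl-3-oxo-5-(prop-1-en-2-yl)cyclohexyl]-2-methylpropanoate
Product: 8 methyl 2-[(1R,2S)-2-(2-methoxy-2-oxoethyl)-2-methyl-3-oxocyclohexyl]-2-methylpropanoate, via methoxy hydroperoxide 7 (not isolated)
Conditions: O3, MeOH, −78 °C; then PhSH, FeSO4·7H2O, −78 °C → rt
Reagents that add atoms: none
Why: Hydrodealkenylation by ozonolysis and iron-mediated fragmentation, in which divalent iron reduces the α-methoxy hydroperoxide to an alkoxy radical that undergoes β-scission to methyl acetate and a secondary C7 radical, which takes hydrogen from PhSH, so the controlling stereocentre is erased without touching C5 or C10.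

Step 4
Reactants: 8 methyl 2-[(1R,2S)-2-(2-methoxy-2-oxoethyl)-2-methyl-3-oxocyclohexyl]-2-methylpropanoate
Product: 9 methyl 2-[(6S,7R)-6-(2-methoxy-2-oxoethyl)-6-methyl-1,4-dioxaspiro[4.5]decan-7-yl]-2-methylpropanoate
Conditions: Me3SiOCH2CH2OSiMe3, Me3SiOTf (cat.), CH2Cl2, −78 → −20 °C
Reagents that add atoms: 1,2-bis(trimethylsilyloxy)ethane, C[Si](C)(C)OCCO[Si](C)(C)C
Why: Silyl-triflate-catalysed ketalisation with the bis-silyl glycol ether, the usual method for a ketone next to a quaternary carbon, masks C9 under aprotic conditions that leave both methyl esters untouched.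

Step 5
Reactants: 9 methyl 2-[(6S,7R)-6-(2-methoxy-2-oxoethyl)-6-methyl-1,4-dioxaspiro[4.5]decan-7-yl]-2-methylpropanoate
Product: 10 2-[(6S,7S)-6-(2-hydroxyethyl)-6-methyl-1,4-dioxaspiro[4.5]decan-7-yl]-2-methylpropan-1-ol
Conditions: LiAlH4, THF, 0 °C → rt
Reagents that add atoms: none
Why: Hydride reduction of both esters to primary alcohols with LiAlH4, to which the dioxolane is inert (the C7 descriptor changes only because the priorities change).

Step 6
Reactants: 10 2-[(6S,7S)-6-(2-hydroxyethyl)-6-methyl-1,4-dioxaspiro[4.5]decan-7-yl]-2-methylpropan-1-ol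
Product: 11 2-methyl-2-[(6S,7S)-6-methyl-6-(2-oxoethyl)-1,4-dioxaspiro[4.5]decan-7-yl]propanal
Conditions: Dess–Martin periodinane (2.5 equiv), NaHCO3, CH2Cl2, 0 °C → rt; used crude
Reagents that add atoms: none
Why: Dess–Martin oxidation of both primary alcohols under buffered conditions should give the 1,6-dialdehyde without ketal loss and without a stereocentre at risk, since C4 is quaternary and C1 is a methylene.

Step 7
Reactants: 11 2-methyl-2-[(6S,7S)-6-methyl-6-(2-oxoethyl)-1,4-dioxaspiro[4.5]decan-7-yl]propanal
Product: 12 (2R,3S,5S,10S)-9,9-(ethylenedioxy)-4,4,10-trimethyl-trans-decalin-2,3-diol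
Conditions: SmI2 (2.5 equiv), t-BuOH (2 equiv), THF, −78 °C → rt; dialdehyde added to the reductant
Reagents that add atoms: none
Why: Pinacol cyclisation in which two single-electron transfers from divalent samarium turn the C2 and C3 aldehydes into ketyls held on trivalent samarium that join to form the C2–C3 bond, the samarium diolate then being protonated by t-BuOH. The closest known reaction type is the SmI2-mediated intramolecular pinacol coupling of 1,6-dialdehydes to cis-cyclohexane-1,2-diols. Ring A closes as a six-membered carbocycle, in the 6-exo-trig sense if one ketyl adds to the second samarium-bound carbonyl or by direct combination of the 1,6-related ketyl pair, and it is trans-fused to ring B because the two arms already sit trans and equatorial on C5 and C10. The cis relation of C2–O and C3–O follows from both oxygens bridging one samarium, which keeps the O–C–C–O dihedral small in the transition state; the α orientation of the pair (C2–O equatorial, C3–O axial) follows from the substrate, since the other cis pair would place C2–O syn-axial to the β-methyl groups on C4 and C10. The step needs chemoselectivity for the aldehydes, which the dioxolane on C9 secures, and cis selectivity, which additive-free SmI2 at low temperature with a mild proton source should secure by keeping the chelate intact.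

Step 8
Reactants: 12 (2R,3S,5S,10S)-9,9-(ethylenedioxy)-4,4,10-trimethyl-trans-decalin-2,3-diol
Product: 14 (2R,3S,5S,10S)-2,3-(isopropylidenedioxy)-4,4,10-trimethyl-trans-decalin-9-one, via keto diol 13 (not isolated)
Conditions: p-TsOH·H2O (cat.), acetone–H2O, 50 °C; concentrate; then Me2C(OMe)2, p-TsOH (cat.), acetone, rt
Reagents that add atoms: water, O; 2,2-dimethoxypropane, COC(C)(C)OC
Why: Acid-catalysed ketal hydrolysis frees the hindered C9 ketone, and acetonide formation on the cis-2α,3α-diol then protects ring A for the base and organometallic steps, the hindered ketone not being expected to form a dimethyl ketal.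

Step 9
Reactants: 14 (2R,3S,5S,10S)-2,3-(isopropylidenedioxy)-4,4,10-trimethyl-trans-decalin-9-one
Product: 16 (2R,3S,5S,10S)-2,3-(isopropylidenedioxy)-4,4,10-trimethyl-trans-decal-8-en-9-yl trifluoromethanesulfonate, via potassium enolate 15 (not isolated)
Conditions: KN(SiMe3)2, THF, −78 °C; then PhN(SO2CF3)2, −78 → 0 °C
Reagents that add atoms: N-phenylbis(trifluoromethanesulfonimide), O=S(=O)(N(c1ccccc1)S(=O)(=O)C(F)(F)F)C(F)(F)F
Why: Enol triflate formation is regiospecific because C8 is the only enolisable position of the C9 ketone (C10 is quaternary), so the potassium enolate is trapped on oxygen by the triflimide.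

Step 10
Reactants: 17 (3R)-5-methoxy-3-methyl-5-oxopentanoic acid
Product: 19 (4S)-4-methyloxan-2-one, via hydroxy acid 18 (not isolated)
Conditions: LiBH4, THF, 0 → 50 °C; then 2 M HCl, rt
Reagents that add atoms: none
Why: Chemoselective LiBH4 reduction of the ester in the presence of the lithium carboxylate followed by acid lactonisation leaves the stereocentre untouched, its descriptor changing from R to S only because the priorities change.

Step 11
Reactants: 19 (4S)-4-methyloxan-2-one
Product: 21 methyl (3R)-5-iodo-3-methylpentanoate, via silyl ester 20 (not isolated)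
Conditions: Me3SiI, CH2Cl2, 0 °C → rt; then MeOH, 50 °C
Reagents that add atoms: iodotrimethylsilane, C[Si](C)(C)I; methanol, CO
Why: Lactone ring opening by Me3SiI (iodide attacks the O-alkyl carbon of the silylated lactone in an SN2 step) followed by acid-catalysed methanolysis of the silyl ester gives the ω-iodo methyl ester without involving C3.

Step 12
Reactants: 16 (2R,3S,5S,10S)-2,3-(isopropylidenedioxy)-4,4,10-trimethyl-trans-decal-8-en-9-yl trifluoromethanesulfonate; 21 methyl (3R)-5-iodo-3-methylpentanoate
Product: 23 methyl (13S)-2α,3α-(isopropylidenedioxy)-17-norlabd-8-en-15-oate, via alkylzinc iodide 22 (not isolated)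
Conditions: 21, Zn dust (activated with Me3SiCl and BrCH2CH2Br), DMA, 40 °C; then 16, PdCl2(dppf) (5 mol%), THF–DMA, 60 °C
Reagents that add atoms: none
Why: Negishi cross-coupling in which zinc insertion into the primary iodide gives an ester-tolerant alkylzinc iodide that couples with the alkenyl triflate under zerovalent palladium catalysis (oxidative addition, transmetalation, reductive elimination) to form C9–C11.

Step 13
Reactants: 23 methyl (13S)-2α,3α-(isopropylidenedioxy)-17-norlabd-8-en-15-oate
Product: 25 methyl (13S)-8α-hydroxy-2α,3α-(isopropylidenedioxy)-17-norlabdan-15-oate, via alkylborane 24 (not isolated)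
Conditions: BH3·THF (1.5 equiv), THF, 0 °C → rt; then NaBO3·4H2O, H2O, rt
Reagents that add atoms: sodium perborate, [Na+].[Na+].O[B-]1(O)OO[B-](O)(O)OO1
Why: Hydroboration–oxidation places boron on the less substituted C8 and hydrogen on C9 in a syn addition from the α-face, opposite the axial C10 methyl group, which sets C9 with 9α-H and the chain β, while the ester should survive BH3 at 0 °C and the near-neutral perborate oxidation.

Step 14
Reactants: 25 methyl (13S)-8α-hydroxy-2α,3α-(isopropylidenedioxy)-17-norlabdan-15-oate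
Product: 26 methyl (13S)-2α,3α-(isopropylidenedioxy)-8-oxo-17-norlabdan-15-oate
Conditions: Dess–Martin periodinane, NaHCO3, CH2Cl2, 0 °C
Reagents that add atoms: none
Why: Dess–Martin oxidation of the secondary alcohol under buffered, non-basic conditions should give the C8 ketone without epimerising the adjacent C9 centre.

Step 15
Reactants: 26 methyl (13S)-2α,3α-(isopropylidenedioxy)-8-oxo-17-norlabdan-15-oate
Product: 28 methyl (13S)-2α,3α-(isopropylidenedioxy)-8-(trifluoromethylsulfonyloxy)-17-norlabd-7-en-15-oate, via potassium enolate 27 (not isolated)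
Conditions: KN(SiMe3)2 (1.05 equiv), THF, −78 °C (ketone added to base); then N-(5-chloropyridin-2-yl)bis(trifluoromethanesulfonimide), −78 °C
Reagents that add atoms: N-(5-chloropyridin-2-yl)bis(trifluoromethanesulfonimide), O=S(=O)(N(c1ccc(Cl)cn1)S(=O)(=O)C(F)(F)F)C(F)(F)F
Why: Kinetic enolisation with a hindered amide base at −78 °C removes a C7 proton instead of the hindered tertiary C9 proton or the less acidic ester α-protons, and the reactive pyridyl triflimide traps the Δ7 enolate at that temperature as the enol triflate, so C9 is not epimerised.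

Step 16
Reactants: 28 methyl (13S)-2α,3α-(isopropylidenedioxy)-8-(trifluoromethylsulfonyloxy)-17-norlabd-7-en-15-oate
Product: 29 methyl (13S)-2α,3α-(isopropylidenedioxy)labd-7-en-15-oate
Conditions: MeZnCl, Pd(PPh3)4 (5 mol%), THF, 50 °C
Reagents that add atoms: methylzinc chloride, C[Zn]Cl
Why: Negishi coupling of the alkenyl triflate with MeZnCl installs the C8 methyl group (C17) with the double bond fixed at C7–C8 and tolerates the ester and the acetonide.

Step 17
Reactants: 29 methyl (13S)-2α,3α-(isopropylidenedioxy)labd-7-en-15-oate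
Product: 30 methyl (13S)-2α,3α-dihydroxylabd-7-en-15-oate
Conditions: AcOH–H2O (4:1), 40 °C
Reagents that add atoms: none
Why: Mild aqueous acid hydrolysis of the acetonide releases the cis-diol without isomerising the trisubstituted Δ7 alkene or cleaving the methyl ester.

Step 18
Reactants: 30 methyl (13S)-2α,3α-dihydroxylabd-7-en-15-oate
Product: 31 methyl (13S)-2α-acetoxy-3α-hydroxylabd-7-en-15-oate
Conditions: Ac2O (1.1 equiv), pyridine, CH2Cl2, 0 °C
Reagents that add atoms: acetic anhydride, CC(=O)OC(C)=O
Why: Selective acylation is expected because the equatorial C2 hydroxyl reacts with Ac2O and pyridine much faster than the axial C3 hydroxyl, which is neopentylic and flanked by the C4 gem-dimethyl group.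

**Compound list**

1 | (R)-(−)-carvone, (5R)-2-methyl-5-(prop-1-en-2-yl)cyclohex-2-en-1-one | CC1=CC[C@H](CC1=O)C(C)=C | starting material
2 | 1-methoxy-2-methyl-1-(trimethylsilyloxy)prop-1-ene | COC(O[Si](C)(C)C)=C(C)C | starting material
3 | methyl 2-methyl-2-[(1R,5R)-2-methyl-5-(prop-1-en-2-yl)-3-(trimethylsilyloxy)cyclohex-2-en-1-yl]propanoate | C[Si](C)(C)OC1=C(C)[C@H](C(C)(C)C(=O)OC)C[C@@H](C(C)=C)C1 | intermediate
4 | methyl bromoacetate | COC(=O)CBr | starting material
5 | benzyltrimethylammonium enolate of the C9 ketone (from 3, not isolated) | [O-]C1=C(C)[C@H](C(C)(C)C(=O)OC)C[C@@H](C(C)=C)C1.C[N+](C)(C)Cc1ccccc1 | intermediate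
6 | methyl 2-[(1R,2S,5R)-2-(2-methoxy-2-oxoethyl)-2-methyl-3-oxo-5-(prop-1-en-2-yl)cyclohexyl]-2-methylpropanoate | O=C1C[C@H](C(C)=C)C[C@@H](C(C)(C)C(=O)OC)[C@]1(C)CC(=O)OC | intermediate
7 | α-methoxy hydroperoxide from the isopropenyl group of 6 (hydroperoxy carbon as a mixture, not isolated) | O=C1C[C@H](C(C)(OC)OO)C[C@@H](C(C)(C)C(=O)OC)[C@]1(C)CC(=O)OC | intermediate
8 | methyl 2-[(1R,2S)-2-(2-methoxy-2-oxoethyl)-2-methyl-3-oxocyclohexyl]-2-methylpropanoate | O=C1CCC[C@@H](C(C)(C)C(=O)OC)[C@]1(C)CC(=O)OC | intermediate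
9 | methyl 2-[(6S,7R)-6-(2-methoxy-2-oxoethyl)-6-methyl-1,4-dioxaspiro[4.5]decan-7-yl]-2-methylpropanoate | C12(OCCO2)CCC[C@@H](C(C)(C)C(=O)OC)[C@]1(C)CC(=O)OC | intermediate
10 | 2-[(6S,7S)-6-(2-hydroxyethyl)-6-methyl-1,4-dioxaspiro[4.5]decan-7-yl]-2-methylpropan-1-ol | C12(OCCO2)CCC[C@@H](C(C)(C)CO)[C@]1(C)CCO | intermediate
11 | 2-methyl-2-[(6S,7S)-6-methyl-6-(2-oxoethyl)-1,4-dioxaspiro[4.5]decan-7-yl]propanal (ring B dialdehyde, arms trans on C5 and C10, C9 ketal) | C12(OCCO2)CCC[C@@H](C(C)(C)C=O)[C@]1(C)CC=O | intermediate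
12 | (2R,3S,5S,10S)-9,9-(ethylenedioxy)-4,4,10-trimethyl-trans-decalin-2,3-diol (2α,3α-diol, 5α-H, 10β-methyl) | C12(OCCO2)CCC[C@H]3C(C)(C)[C@H](O)[C@H](O)C[C@]13C | intermediate
13 | (2R,3S,5S,10S)-2,3-dihydroxy-4,4,10-trimethyl-trans-decalin-9-one (not isolated) | O=C1CCC[C@H]2C(C)(C)[C@H](O)[C@H](O)C[C@]12C | intermediate
14 | (2R,3S,5S,10S)-2,3-(isopropylidenedioxy)-4,4,10-trimethyl-trans-decalin-9-one | O=C1CCC[C@H]2C(C)(C)[C@@H]3OC(C)(C)O[C@@H]3C[C@]12C | intermediate
15 | potassium Δ8 enolate of 14 (not isolated) | [K+].[O-]C1=CCC[C@H]2C(C)(C)[C@@H]3OC(C)(C)O[C@@H]3C[C@]12C | intermediate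
16 | (2R,3S,5S,10S)-2,3-(isopropylidenedioxy)-4,4,10-trimethyl-trans-decal-8-en-9-yl trifluoromethanesulfonate | FC(F)(F)S(=O)(=O)OC1=CCC[C@H]2C(C)(C)[C@@H]3OC(C)(C)O[C@@H]3C[C@]12C | intermediate
17 | (3R)-5-methoxy-3-methyl-5-oxopentanoic acid, (R)-methyl hydrogen 3-methylglutarate | COC(=O)C[C@H](C)CC(=O)O | starting material
18 | (3S)-5-hydroxy-3-methylpentanoic acid (as lithium salt, not isolated) | OCC[C@H](C)CC(=O)O | intermediate
19 | (4S)-4-methyloxan-2-one | O=C1C[C@@H](C)CCO1 | intermediate
20 | trimethylsilyl (3R)-5-iodo-3-methylpentanoate (not isolated) | C[Si](C)(C)OC(=O)C[C@@H](C)CCI | intermediate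
21 | methyl (3R)-5-iodo-3-methylpentanoate | COC(=O)C[C@@H](C)CCI | intermediate
22 | [(3R)-5-methoxy-3-methyl-5-oxopentyl]zinc iodide (not isolated) | COC(=O)C[C@@H](C)CC[Zn]I | intermediate
23 | methyl (13S)-2α,3α-(isopropylidenedioxy)-17-norlabd-8-en-15-oate | COC(=O)C[C@@H](C)CCC1=CCC[C@H]2C(C)(C)[C@@H]3OC(C)(C)O[C@@H]3C[C@]12C | intermediate
24 | 8α-boryl adduct of 23, 9α-H (monoalkylborane, not isolated) | COC(=O)C[C@@H](C)CC[C@H]1[C@H](B)CC[C@H]2C(C)(C)[C@@H]3OC(C)(C)O[C@@H]3C[C@]12C | intermediate
25 | methyl (13S)-8α-hydroxy-2α,3α-(isopropylidenedioxy)-17-norlabdan-15-oate (9α-H) | COC(=O)C[C@@H](C)CC[C@H]1[C@H](O)CC[C@H]2C(C)(C)[C@@H]3OC(C)(C)O[C@@H]3C[C@]12C | intermediate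
26 | methyl (13S)-2α,3α-(isopropylidenedioxy)-8-oxo-17-norlabdan-15-oate | COC(=O)C[C@@H](C)CC[C@H]1C(=O)CC[C@H]2C(C)(C)[C@@H]3OC(C)(C)O[C@@H]3C[C@]12C | intermediate
27 | potassium Δ7 enolate of 26 (not isolated) | COC(=O)C[C@@H](C)CC[C@H]1C([O-])=CC[C@H]2C(C)(C)[C@@H]3OC(C)(C)O[C@@H]3C[C@]12C.[K+] | intermediate
28 | methyl (13S)-2α,3α-(isopropylidenedioxy)-8-(trifluoromethylsulfonyloxy)-17-norlabd-7-en-15-oate | COC(=O)C[C@@H](C)CC[C@H]1C(OS(=O)(=O)C(F)(F)F)=CC[C@H]2C(C)(C)[C@@H]3OC(C)(C)O[C@@H]3C[C@]12C | intermediate
29 | methyl (13S)-2α,3α-(isopropylidenedioxy)labd-7-en-15-oate | COC(=O)C[C@@H](C)CC[C@H]1C(C)=CC[C@H]2C(C)(C)[C@@H]3OC(C)(C)O[C@@H]3C[C@]12C | intermediate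
30 | methyl (13S)-2α,3α-dihydroxylabd-7-en-15-oate | COC(=O)C[C@@H](C)CC[C@H]1C(C)=CC[C@H]2C(C)(C)[C@H](O)[C@H](O)C[C@]12C | intermediate
31 | methyl (13S)-2α-acetoxy-3α-hydroxylabd-7-en-15-oate | COC(=O)C[C@@H](C)CC[C@H]1C(C)=CC[C@H]2C(C)(C)[C@H](O)[C@H](OC(C)=O)C[C@]12C | target

**Step count and risks**

Total: 18 steps. Longest linear sequence: 16 steps (1–9 and 12–18) from (R)-carvone; the side-chain iodide takes 2 steps (10 and 11).

Steps most likely to fail:

1. Step 7. The samarium chelate may not hold, so that the diequatorial trans-diol forms, or the aldehydes may be reduced to alcohols before they couple. The fallback keeps the C2–C3 disconnection but closes ring A at the alkene level. It sets out from dialdehyde 11: McMurry coupling (TiCl3, Zn–Cu, pyridine, DME, reflux) should give the ring A alkene 9,9-(ethylenedioxy)-4,4,10-trimethyl-trans-decal-2-ene F1. Dihydroxylation with OsO4 (cat.) and N-methylmorpholine N-oxide should then add both oxygens from the α-face, away from the axial methyl groups on C4 and C10, and return to the route at diol 12.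

2. Step 2. At the congested C10 the ammonium enolate may be alkylated on oxygen, protonated by adventitious water, or attacked with poor facial selectivity. The fallback replaces the basic enolate by a Lewis acid alkylation with a thionium electrophile. It sets out from silyl enol ether 3: methyl chloro(phenylsulfanyl)acetate with ZnBr2 in CH2Cl2 should give methyl 2-[(1S,2S,5R)-2-[2-methoxy-2-oxo-1-(phenylsulfanyl)ethyl]-2-methyl-3-oxo-5-(prop-1-en-2-yl)cyclohexyl]-2-methylpropanoate F2 (either configuration at the sulfur-bearing carbon; same ring configuration as 6). Radical desulfurisation with Bu3SnH and AIBN in toluene at 80 °C should then return to the route at keto diester 6.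

3. Step 12. Transmetalation of the alkylzinc iodide onto the hindered C9 palladium centre may be slow, so that the triflate is reduced or the zinc reagent homocouples. The fallback joins the chain by B-alkyl Suzuki–Miyaura coupling. It sets out from iodide 21: dehydroiodination (DBU, 80 °C) should give methyl (3R)-3-methylpent-4-enoate F3, and hydroboration with 9-borabicyclo[3.3.1]nonane in THF should give methyl (3S)-5-(9-borabicyclo[3.3.1]nonan-9-yl)-3-methylpentanoate F4. Coupling of F4 with triflate 16 (PdCl2(dppf), Cs2CO3, AsPh3, DMF–THF–H2O, 50 °C) should return to the route at alkene 23.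

**Further compounds**

F1 | step 7 | 9,9-(ethylenedioxy)-4,4,10-trimethyl-trans-decal-2-ene (5S,10S, labdane numbering) | C12(OCCO2)CCC[C@H]3C(C)(C)C=CC[C@]13C
F2 | step 2 | methyl 2-[(1S,2S,5R)-2-[2-methoxy-2-oxo-1-(phenylsulfanyl)ethyl]-2-methyl-3-oxo-5-(prop-1-en-2-yl)cyclohexyl]-2-methylpropanoate | O=C1C[C@H](C(C)=C)C[C@@H](C(C)(C)C(=O)OC)[C@]1(C)C(Sc2ccccc2)C(=O)OC
F3 | step 12 | methyl (3R)-3-methylpent-4-enoate | COC(=O)C[C@@H](C)C=C
F4 | step 12 | methyl (3S)-5-(9-borabicyclo[3.3.1]nonan-9-yl)-3-methylpentanoate | COC(=O)C[C@@H](C)CCB1C2CCCC1CCC2
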